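**Retrosynthetic overview**
1. No ring is formed. Both benzene rings are bought with their bromines in place: ring A (the phenol ring) as 2,4-dibromo-6-fluoroaniline 1, and ring B as 2,4-dibromophenol 2.
2. The only strategic bond is the diaryl ether C–O bond. It is cut on the ring A side (C2–O), which pairs two innately nucleophilic sites: the ortho-carbon of a phenol (an enol carbon) and a phenol oxygen.
3. Ring A is therefore used with reversed polarity. Aniline 1 goes to diazonium salt 3 and then to o-quinone diazide 4 (diazotisation, then hydroxy-defluorination ortho to N2+). Diazide 4 is the precursor of rhodium quinoid carbene 5, an aromatic enolonium equivalent.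
4. O–H insertion of 2 into 5 (by way of oxonium ylide 6) and rearomatisation give target 7 with its free OH. This takes two steps, with no protecting group, no bromination and no catalyst that touches C–Br.

Assumption: the target has no stereocentre and no configurationally stable axis, so it is achiral and the "single enantiomer" is the compound itself.

**Step 1**
Reactants: 1 2,4-dibromo-6-fluoroaniline
Product: 4 3,5-dibromo-6-diazocyclohexa-2,4-dien-1-one, via diazonium tetrafluoroborate 3 (not isolated)
Conditions: t-BuONO (1.2 equiv), 48% aq HBF4 (2 equiv), MeCN, 0 °C, 30 min; then CH2Cl2, aq NaHCO3 to pH 6–7, 0 °C to rt, 3 h, dark; concentrate below 30 °C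
Reagents that add atoms: tert-butyl nitrite CC(C)(C)ON=O; water O
Why: Diazotisation gives 3, in which the diazonio group (the strongest activator for SNAr) makes the ortho C–F bond so labile that water replaces fluoride far faster than either bromide (hydroxy-dehalogenation of an o-halodiazonium salt, the classical entry to o-quinone diazides), and loss of a proton gives neutral, extractable 4 with oxygen and diazo carbon in the required 1,2-relationship; no stereocentre is formed.

**Step 2**
Reactants: 4 3,5-dibromo-6-diazocyclohexa-2,4-dien-1-one; 2 2,4-dibromophenol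
Product: 7 3,5-dibromo-2-(2,4-dibromophenoxy)phenol, via rhodium quinoid carbene 5 (not isolated), via oxonium ylide 6 (not isolated)
Conditions: Rh2(OAc)4 (2 mol %), 2 (3 equiv), 4 Å MS, ClCH2CH2Cl, 70 °C, 4 added over 4 h, dark, N2 atmosphere
Reagents that add atoms: none
Why: Proposed new method: the divalent-rhodium dimer Rh2(OAc)4 expels N2 from 4 to give quinoid carbene 5, in which C2 of ring A (normally a nucleophilic enol carbon) is electrophilic like an enolonium ion, so the O–H of 2 (its ring carbons blocked or deactivated by two bromines, which disfavours C-attack) adds to give oxonium ylide 6, and a proton shift driven by rearomatisation delivers 7 with its free OH, the closest known reaction type being the rhodium-carbenoid O–H insertion of diazonaphthoquinones into alcohols and of α-diazocarbonyl compounds into phenols; slow addition of 4 and excess 2 hold back carbene dimerisation, Wolff ring contraction and a second insertion into 7, the four C–Br bonds are inert to this catalyst, and no stereocentre is formed.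

**Compound list**
1 | 2,4-dibromo-6-fluoroaniline | Nc1c(F)cc(Br)cc1Br | starting material
2 | 2,4-dibromophenol | Oc1ccc(Br)cc1Br | starting material
3 | 2,4-dibromo-6-fluorobenzenediazonium tetrafluoroborate | N#[N+]c1c(F)cc(Br)cc1Br.F[B-](F)(F)F | intermediate (not isolated)
4 | 3,5-dibromo-6-diazocyclohexa-2,4-dien-1-one (3,5-dibromo-o-benzoquinone 2-diazide) | O=C1C=C(Br)C=C(Br)C1=[N+]=[N-] | intermediate
5 | rhodium quinoid carbene: 2,4-dibromo-6-oxocyclohexa-2,4-dien-1-ylidene bound axially to dirhodium tetraacetate | O=C1C=C(Br)C=C(Br)C1=[Rh+2][Rh+2].CC(=O)[O-].CC(=O)[O-].CC(=O)[O-].CC(=O)[O-] | intermediate (not isolated)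
6 | oxonium ylide: 3,5-dibromo-2-[(2,4-dibromophenyl)oxonio]phenolate | [O-]c1cc(Br)cc(Br)c1[OH+]c1ccc(Br)cc1Br | intermediate (not isolated)
7 | 3,5-dibromo-2-(2,4-dibromophenoxy)phenol (achiral) | Oc1cc(Br)cc(Br)c1Oc1ccc(Br)cc1Br | target

**Total step count:** 2. **Longest linear sequence:** 2 (1 → 4 → 7).

**Steps most likely to fail**
The route has only two steps, so the three entries are two separate failure modes of step 2 and one of step 1.

(a) Step 2, carbene not captured (most likely). Carbene 5 may ring-contract (Wolff), abstract hydrogen or dimerise faster than the weakly nucleophilic phenol 2 adds. The fallback uses normal polarity and a latent phenol. It sets out from 2 and comes back at 7. Phenol 2 displaces fluoride from purchased 3,5-dibromo-2-fluorobenzaldehyde (O=Cc1cc(Br)cc(Br)c1F) by SNAr ortho to the formyl group (K2CO3, DMF, 90 °C) to give 3,5-dibromo-2-(2,4-dibromophenoxy)benzaldehyde F1. Baeyer–Villiger oxidation (mCPBA, CH2Cl2, reflux) gives 3,5-dibromo-2-(2,4-dibromophenoxy)phenyl formate F2. Methanolysis (K2CO3, MeOH, rt) gives 7.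

(b) Step 1. At pH 6–7 the electron-poor diazonium salt 3 may lose N2 through the radical diazohydroxide pathway faster than water displaces fluoride. The fallback installs oxygen first and the diazo group last. It sets out from 1 and comes back at 4. Oxidation of 1 (NaBO3·4H2O, AcOH, 55 °C) gives 1,5-dibromo-3-fluoro-2-nitrobenzene F3. SNAr with hydroxide at the C–F bond ortho to the nitro group (KOH, DMSO/H2O, 40 °C, then HCl) gives 3,5-dibromo-2-nitrophenol F4. A reduction that spares C–Br (Fe, NH4Cl, EtOH/H2O, 70 °C) gives 2-amino-3,5-dibromophenol F5. Diazotisation of this o-aminophenol (t-BuONO, MeCN, 0 °C) gives 4.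

(c) Step 2, wrong chemoselectivity. Carbene 5 forms but attacks C6 of 2 (C–C coupling) or the OH of product 7. The fallback keeps the polarity inversion at the same ring A carbon but places it on trivalent iodine instead of a carbene. It sets out from 4 and comes back at 7.
- Aqueous HI (MeCN, 0 °C to rt) converts 4 by iodo-dediazoniation into 3,5-dibromo-2-iodophenol F6.
- MeI and K2CO3 in acetone give 1,5-dibromo-2-iodo-3-methoxybenzene F7.
- mCPBA and TsOH·H2O (MeCN, 77 °C) give 1,5-dibromo-2-[hydroxy(tosyloxy)-λ3-iodanyl]-3-methoxybenzene F8.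
- F8 reacts in the same flask with 1,3,5-trimethoxybenzene to give (2,4-dibromo-6-methoxyphenyl)(2,4,6-trimethoxyphenyl)iodonium 4-methylbenzenesulfonate F9.
- Metal-free ligand coupling with 2 (K2CO3, MeCN, 60 °C), in which the electron-rich trimethoxyphenyl group stays on iodine, gives 1,5-dibromo-2-(2,4-dibromophenoxy)-3-methoxybenzene F10.
- BBr3 (CH2Cl2, −78 °C to rt) gives 7.

**Further compounds**
F1 | step 2 | 3,5-dibromo-2-(2,4-dibromophenoxy)benzaldehyde | O=Cc1cc(Br)cc(Br)c1Oc1ccc(Br)cc1Br
F2 | step 2 | 3,5-dibromo-2-(2,4-dibromophenoxy)phenyl formate | O=COc1cc(Br)cc(Br)c1Oc1ccc(Br)cc1Br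
F3 | step 1 | 1,5-dibromo-3-fluoro-2-nitrobenzene | O=[N+]([O-])c1c(F)cc(Br)cc1Br
F4 | step 1 | 3,5-dibromo-2-nitrophenol | O=[N+]([O-])c1c(O)cc(Br)cc1Br
F5 | step 1 | 2-amino-3,5-dibromophenol | Nc1c(O)cc(Br)cc1Br
F6 | step 2 | 3,5-dibromo-2-iodophenol | Oc1cc(Br)cc(Br)c1I
F7 | step 2 | 1,5-dibromo-2-iodo-3-methoxybenzene | COc1cc(Br)cc(Br)c1I
F8 | step 2 | 1,5-dibromo-2-[hydroxy(tosyloxy)-λ3-iodanyl]-3-methoxybenzene | COc1cc(Br)cc(Br)c1I(O)OS(=O)(=O)c1ccc(C)cc1
F9 | step 2 | (2,4-dibromo-6-methoxyphenyl)(2,4,6-trimethoxyphenyl)iodonium 4-methylbenzenesulfonate | COc1cc(Br)cc(Br)c1[I+]c1c(OC)cc(OC)cc1OC.Cc1ccc(cc1)S(=O)(=O)[O-]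
F10 | step 2 | 1,5-dibromo-2-(2,4-dibromophenoxy)-3-methoxybenzene | COc1cc(Br)cc(Br)c1Oc1ccc(Br)cc1Br
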